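**Retrosynthetic overview**
1. Late disconnections: C12–C13 (Negishi coupling with a preformed bromobutenolide), C8=C17 (Wittig reaction on a C8 ketone) and the C19 acetate (from a C19 carboxyl group).
2. Key disconnection: the C3–C4 bond of ring A, made by an Ireland–Claisen ring contraction of a bicyclic δ-lactone. The enabling feature is that C4 of ring A carries an oxidised carbon (C19) and is joined through C5–C10 to C1. A lactone ring (O, C19, C4, C5, C10, C1) with a vinyl group (C2=C3) on C1 therefore holds the six atoms C4=C19–O–C1–C2=C3 of a [3,3] shift; C3 is an unsubstituted CH2 in the target. The chirality of C1 is passed to the quaternary C4.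
3. The lactone comes from a ring-B hydroxy ketone by esterification and intramolecular Horner–Wadsworth–Emmons reaction. Ring B with C9 and C10 comes from a commercial cyclohexenone ketal by copper-catalysed asymmetric conjugate vinylation with enolate hydroxymethylation; C1 is set by a ligand-controlled vinylation.
4. Ring order: ring B (present in the starting material) → temporary lactone ring (step 7) → ring A (step 8) → butenolide ring (attached preformed, step 17).

Key step: step 8

Remark: the labdane numbering of the target (C1–C20) is used for all intermediates; the enone ketal, the phosphonopropanoic acid and the bromobutenolide are taken as commercial.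

Step 1
Reactants: 1 1,4-dioxaspiro[4.5]dec-6-en-8-one
Product: 2 7-iodo-1,4-dioxaspiro[4.5]dec-6-en-8-one
Conditions: I2, pyridine, CH2Cl2, 0 °C → rt
Reagents that add atoms: iodine, [I][I]
Why: α-Iodination of a cyclic enone (conjugate addition of pyridine, iodination of the enolate, elimination) places the halogen only on the enone α-carbon, the future C10; no stereocentre is formed.

Step 2
Reactants: 2 7-iodo-1,4-dioxaspiro[4.5]dec-6-en-8-one
Product: 3 7-methyl-1,4-dioxaspiro[4.5]dec-6-en-8-one
Conditions: trimethylboroxine, PdCl2(dppf) (5 mol %), K2CO3, dioxane/H2O, 90 °C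
Reagents that add atoms: trimethylboroxine, CB1OB(C)OB(C)O1
Why: Suzuki–Miyaura methylation of the α-iodoenone installs the C10 methyl group (C20) and leaves the ketal untouched; no stereocentre is formed.

Step 3
Reactants: 3 7-methyl-1,4-dioxaspiro[4.5]dec-6-en-8-one
Product: 5 (6S,7R)-7-(hydroxymethyl)-7-methyl-6-vinyl-1,4-dioxaspiro[4.5]decan-8-one, via bromomagnesium enolate 4 (not isolated)
Conditions: CH2=CHMgBr, copper thiophene-2-carboxylate (5 mol %), chiral N-heterocyclic carbene ligand (6 mol %), Et2O, −78 °C; then CH2O (gas, cracked from paraformaldehyde), −78 → −30 °C; aq. NH4Cl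
Reagents that add atoms: vinylmagnesium bromide, C=C[Mg]Br; formaldehyde, C=O
Why: Copper-catalysed asymmetric conjugate addition should set C9 under ligand control, and the tetrasubstituted magnesium enolate is then hydroxymethylated (aldol trapping) on the face anti to the new vinyl group, which sets the quaternary C10 with its methyl cis to the C9 vinyl.

Step 4
Reactants: 5 (6S,7R)-7-(hydroxymethyl)-7-methyl-6-vinyl-1,4-dioxaspiro[4.5]decan-8-one
Product: 6 (6S,7R)-7-methyl-8-oxo-6-vinyl-1,4-dioxaspiro[4.5]decane-7-carbaldehyde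
Conditions: Dess–Martin periodinane, CH2Cl2, 0 °C → rt
Reagents that add atoms: none
Why: Dess–Martin oxidation of the neopentyl primary alcohol should give the non-enolisable β-keto aldehyde (C1) without touching a stereocentre.

Step 5
Reactants: 6 (6S,7R)-7-methyl-8-oxo-6-vinyl-1,4-dioxaspiro[4.5]decane-7-carbaldehyde
Product: 7 (6S,7R)-7-[(1S)-1-hydroxyprop-2-en-1-yl]-7-methyl-6-vinyl-1,4-dioxaspiro[4.5]decan-8-one
Conditions: Zn(CH=CH2)2, (−)-3-exo-morpholinoisoborneol (10 mol %), toluene, −20 → 0 °C; aq. NH4Cl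
Reagents that add atoms: divinylzinc, C=C[Zn]C=C
Why: Amino-alcohol-catalysed enantioselective addition of an alkenylzinc reagent attacks only the aldehyde (the ketone is inert) and should set C1 as 1S under ligand control.

Step 6
Reactants: 7 (6S,7R)-7-[(1S)-1-hydroxyprop-2-en-1-yl]-7-methyl-6-vinyl-1,4-dioxaspiro[4.5]decan-8-one; 8 2-(diethoxyphosphoryl)propanoic acid
Product: 9 (1S)-1-[(6S,7R)-7-methyl-8-oxo-6-vinyl-1,4-dioxaspiro[4.5]decan-7-yl]prop-2-en-1-yl 2-(diethoxyphosphoryl)propanoate
Conditions: N,N'-dicyclohexylcarbodiimide, DMAP, CH2Cl2, 0 °C → rt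
Reagents that add atoms: none
Why: Steglich esterification acylates the C1 hydroxyl with retention; the phosphonate carbon is a mixture of epimers that disappears in the next step.

Step 7
Reactants: 9 (1S)-1-[(6S,7R)-7-methyl-8-oxo-6-vinyl-1,4-dioxaspiro[4.5]decan-7-yl]prop-2-en-1-yl 2-(diethoxyphosphoryl)propanoate
Product: 10 (1S,9S,10S)-bicyclic lactone: δ-lactone O–C1–C10–C5(=C4(CH3))–C19(=O) fused to ring B, with C1 vinyl, C9 vinyl, C10 methyl and C8 ethylene ketal
Conditions: NaH, THF, 0 → 60 °C
Reagents that add atoms: none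
Why: Intramolecular Horner–Wadsworth–Emmons olefination of the C5 ketone closes the α,β-unsaturated δ-lactone; the ring forces C19 cis to C10 across the new C4=C5 bond, and no stereocentre is formed.

Step 8
Reactants: 10 (1S,9S,10S)-bicyclic lactone
Product: 13 (4R,9S,10S)-8,8-ethylenedioxy-13,14,15,16,17-pentanor-ent-labda-1,5,11-trien-19-oic acid, via silyl ketene acetal 11 (not isolated), via silyl ester 12 (not isolated)
Conditions: LiN(iPr)2 (1.3 equiv), tBuMe2SiCl, HMPA, THF, −78 °C; then toluene, 90 °C; then aq. citric acid, THF, rt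
Reagents that add atoms: none
Why: γ-Deprotonation at C6 and O-silylation turn the lactone into the cyclic silyl ketene acetal 11, in which the C19=C4 enol unit, the ring oxygen on C1 and the C2=C3 vinyl group form the array of a [3,3]-sigmatropic (Ireland–Claisen) shift: the C1–O bond breaks, C3 bonds to C4 and the ring oxygen ends in the C19 carboxylate. The closest known reactions are the Ireland–Claisen ring contraction of 6-vinyl δ-lactone silyl ketene acetals to cyclohexenecarboxylic acids and the α-selective Claisen shift of ester dienolates. Ring A (C1–C2–C3–C4–C5–C10) closes as the new σ-bond of the pericyclic array, which the lactone tether holds in a boat geometry; the six-membered oxacycle is exchanged for the six-membered carbocycle with the C1=C2 alkene inside the ring. The only new stereocentre, C4, is controlled by C1: the vinyl group can reach C4 only on the lactone face on which it stands (trans to the C10 methyl), so the C19 carboxyl should end cis to the C10 methyl (axial) and the C4 methyl equatorial, while C1 becomes trigonal. The step needs α- and not γ-bonding of the dienolate, and a reachable boat: only C4 lies inside the six-atom array, and keeping C5 trigonal (C5=C6) leaves the lactone an envelope whose C1 flap can tip the vinyl group over C4, which a trans-fused saturated lactone could not do.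

Step 9
Reactants: 13 (4R,9S,10S)-8,8-ethylenedioxy-13,14,15,16,17-pentanor-ent-labda-1,5,11-trien-19-oic acid
Product: 14 (4R,9S,10S)-8,8-ethylenedioxy-13,14,15,16,17-pentanor-ent-labda-1,5,11-trien-19-ol
Conditions: LiAlH4, THF, 0 °C → reflux
Reagents that add atoms: none
Why: Hydride reduction of the hindered carboxylic acid gives the C19 primary alcohol; alkenes and ketal are inert and no stereocentre changes.

Step 10
Reactants: 14 (4R,9S,10S)-8,8-ethylenedioxy-13,14,15,16,17-pentanor-ent-labda-1,5,11-trien-19-ol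
Product: 16 (4R,9S,10S)-8,8-ethylenedioxy-13,14,15,16,17-pentanor-ent-labda-1,5-diene-12,19-diol, via alkylborane 15 (not isolated)
Conditions: 9-BBN (2.5 equiv), THF, 0 °C → rt; then NaOH, H2O2, 0 °C
Reagents that add atoms: hydrogen peroxide, OO
Why: Anti-Markovnikov hydroboration–oxidation; 9-BBN should select the terminal C11=C12 vinyl group over the cis-disubstituted C1=C2 and the trisubstituted C5=C6 alkenes.

Step 11
Reactants: 16 (4R,9S,10S)-8,8-ethylenedioxy-13,14,15,16,17-pentanor-ent-labda-1,5-diene-12,19-diol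
Product: 17 (4R,9S,10S)-8,8-ethylenedioxy-13,14,15,16,17-pentanor-ent-labd-5-ene-12,19-diol
Conditions: H2 (1 atm), RhCl(PPh3)3 (5 mol %), benzene/EtOH, rt
Reagents that add atoms: none
Why: Homogeneous hydrogenation with RhCl(PPh3)3 is sensitive to substitution and should saturate only the cis-disubstituted C1=C2 alkene, leaving the C5=C6 alkene that is flanked by two quaternary carbons; no stereocentre is formed.

Step 12
Reactants: 17 (4R,9S,10S)-8,8-ethylenedioxy-13,14,15,16,17-pentanor-ent-labd-5-ene-12,19-diol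
Product: 18 (4R,5S,9S,10R)-8,8-ethylenedioxy-13,14,15,16,17-pentanor-ent-labdane-12,19-diol
Conditions: Mn(dpm)3 (10 mol %; dpm = dipivaloylmethanate), PhSiH3, tBuOOH, iPrOH, rt
Reagents that add atoms: none
Why: Metal-hydride hydrogen-atom-transfer hydrogenation: hydrogen-atom transfer to C6 gives the tertiary C5 radical, which should be reduced on the face opposite the axial C19 and C20 groups to the thermodynamically preferred trans-decalin, setting C5 (H anti to the C10 methyl).

Step 13
Reactants: 18 (4R,5S,9S,10R)-8,8-ethylenedioxy-13,14,15,16,17-pentanor-ent-labdane-12,19-diol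
Product: 19 (4R,5S,9S,10R)-12,19-dihydroxy-13,14,15,16,17-pentanor-ent-labdan-8-one
Conditions: aq. HCl (1 mol/L), THF, rt
Reagents that add atoms: water, O
Why: Acid hydrolysis of the dioxolane frees the C8 ketone; C9, now α to the ketone, keeps its equatorial side chain, which is the thermodynamically preferred configuration.

Step 14
Reactants: 19 (4R,5S,9S,10R)-12,19-dihydroxy-13,14,15,16,17-pentanor-ent-labdan-8-one
Product: 20 (4R,5S,9R,10S)-13,14,15,16-tetranor-ent-labd-8(17)-ene-12,19-diol
Conditions: Ph3PCH3Br, KOtBu (5 equiv each), toluene, 80 °C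
Reagents that add atoms: methyltriphenylphosphonium bromide, C[P+](c1ccccc1)(c1ccccc1)c1ccccc1.[Br-]
Why: Wittig methylenation of the hindered C8 ketone with excess ylide (the two alkoxides are tolerated) gives the exocyclic C8=C17 alkene; C9 stays in its stable equatorial configuration.

Step 15
Reactants: 20 (4R,5S,9R,10S)-13,14,15,16-tetranor-ent-labd-8(17)-ene-12,19-diol
Product: 21 (4R,5S,9R,10S)-12-iodo-13,14,15,16-tetranor-ent-labd-8(17)-en-19-ol
Conditions: I2, PPh3, imidazole, CH2Cl2, 0 °C
Reagents that add atoms: iodine, [I][I]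
Why: Appel iodination is an SN2 process and should convert only the unhindered C12 primary alcohol, the axial neopentyl C19 alcohol being far slower.

Step 16
Reactants: 21 (4R,5S,9R,10S)-12-iodo-13,14,15,16-tetranor-ent-labd-8(17)-en-19-ol
Product: 22 (4R,5S,9R,10S)-12-iodo-13,14,15,16-tetranor-ent-labd-8(17)-en-19-yl acetate
Conditions: Ac2O, pyridine, DMAP (cat.), CH2Cl2, rt
Reagents that add atoms: acetic anhydride, CC(=O)OC(C)=O
Why: DMAP-catalysed acetylation of the C19 alcohol installs the acetate of the target; no stereocentre is touched.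

Step 17
Reactants: 22 (4R,5S,9R,10S)-12-iodo-13,14,15,16-tetranor-ent-labd-8(17)-en-19-yl acetate; 23 3-bromofuran-2(5H)-one
Product: 25 (4R,5S,9R,10S)-19-acetoxy-ent-labda-8(17),13-dien-16,15-olide (CNP0350004.2), via alkylzinc iodide 24 (not isolated)
Conditions: Zn dust, LiCl, THF, 40 °C; then 23, Pd(OAc)2 (3 mol %), SPhos (6 mol %), THF, rt
Reagents that add atoms: none
Why: Zinc insertion into the primary iodide followed by Negishi cross-coupling with the α-bromobutenolide forms the C12–C13 bond; the acetate, the exocyclic alkene and the lactone tolerate the organozinc reagent.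

**Compound list**
1 | 1,4-dioxaspiro[4.5]dec-6-en-8-one | O=C1CCC2(OCCO2)C=C1 | starting material
2 | 7-iodo-1,4-dioxaspiro[4.5]dec-6-en-8-one | O=C1CCC2(OCCO2)C=C1[I] | intermediate
3 | 7-methyl-1,4-dioxaspiro[4.5]dec-6-en-8-one | O=C1CCC2(OCCO2)C=C1C | intermediate
4 | [(6S)-7-methyl-6-vinyl-1,4-dioxaspiro[4.5]dec-7-en-8-yl]oxymagnesium bromide (bromomagnesium enolate) | Br[Mg]OC1=C(C)[C@H](C=C)C2(OCCO2)CC1 | intermediate
5 | (6S,7R)-7-(hydroxymethyl)-7-methyl-6-vinyl-1,4-dioxaspiro[4.5]decan-8-one | OC[C@@]1(C)[C@H](C=C)C2(OCCO2)CCC1=O | intermediate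
6 | (6S,7R)-7-methyl-8-oxo-6-vinyl-1,4-dioxaspiro[4.5]decane-7-carbaldehyde | O=C[C@@]1(C)[C@H](C=C)C2(OCCO2)CCC1=O | intermediate
7 | (6S,7R)-7-[(1S)-1-hydroxyprop-2-en-1-yl]-7-methyl-6-vinyl-1,4-dioxaspiro[4.5]decan-8-one | C=C[C@H](O)[C@@]1(C)[C@H](C=C)C2(OCCO2)CCC1=O | intermediate
8 | 2-(diethoxyphosphoryl)propanoic acid | CCOP(=O)(OCC)C(C)C(=O)O | starting material
9 | (1S)-1-[(6S,7R)-7-methyl-8-oxo-6-vinyl-1,4-dioxaspiro[4.5]decan-7-yl]prop-2-en-1-yl 2-(diethoxyphosphoryl)propanoate | C=C[C@H](OC(=O)C(C)P(=O)(OCC)OCC)[C@@]1(C)[C@H](C=C)C2(OCCO2)CCC1=O | intermediate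
10 | (1S,9S,10S)-bicyclic lactone: δ-lactone O–C1–C10–C5(=C4(CH3))–C19(=O) fused to ring B; C1 vinyl, C9 vinyl, C10 methyl, C8 ethylene ketal | C=C[C@@H]1OC(=O)C(C)=C2CCC3(OCCO3)[C@@H](C=C)[C@]12C | intermediate
11 | (1S,9S,10S)-silyl ketene acetal of 10: O–C19(OSitBuMe2)=C4(CH3)–C5=C6 | C=C[C@@H]1OC(O[Si](C)(C)C(C)(C)C)=C(C)C2=CCC3(OCCO3)[C@@H](C=C)[C@]12C | intermediate
12 | tert-butyldimethylsilyl (4R,9S,10S)-8,8-ethylenedioxy-13,14,15,16,17-pentanor-ent-labda-1,5,11-trien-19-oate | CC(C)(C)[Si](C)(C)OC(=O)[C@]1(C)CC=C[C@@]2(C)[C@H](C=C)C3(OCCO3)CC=C12 | intermediate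
13 | (4R,9S,10S)-8,8-ethylenedioxy-13,14,15,16,17-pentanor-ent-labda-1,5,11-trien-19-oic acid | OC(=O)[C@]1(C)CC=C[C@@]2(C)[C@H](C=C)C3(OCCO3)CC=C12 | intermediate
14 | (4R,9S,10S)-8,8-ethylenedioxy-13,14,15,16,17-pentanor-ent-labda-1,5,11-trien-19-ol | OC[C@]1(C)CC=C[C@@]2(C)[C@H](C=C)C3(OCCO3)CC=C12 | intermediate
15 | 12-(9-borabicyclo[3.3.1]nonan-9-yl) 19-O-(9-borabicyclo[3.3.1]nonan-9-yl) derivative of 14 (alkylborane and borinate) | B1(OC[C@]2(C)CC=C[C@@]3(C)[C@H](CCB4C5CCCC4CCC5)C4(OCCO4)CC=C23)C2CCCC1CCC2 | intermediate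
16 | (4R,9S,10S)-8,8-ethylenedioxy-13,14,15,16,17-pentanor-ent-labda-1,5-diene-12,19-diol | OC[C@]1(C)CC=C[C@@]2(C)[C@H](CCO)C3(OCCO3)CC=C12 | intermediate
17 | (4R,9S,10S)-8,8-ethylenedioxy-13,14,15,16,17-pentanor-ent-labd-5-ene-12,19-diol | OC[C@]1(C)CCC[C@@]2(C)[C@H](CCO)C3(OCCO3)CC=C12 | intermediate
18 | (4R,5S,9S,10R)-8,8-ethylenedioxy-13,14,15,16,17-pentanor-ent-labdane-12,19-diol | OC[C@]1(C)CCC[C@@]2(C)[C@H](CCO)C3(OCCO3)CC[C@H]12 | intermediate
19 | (4R,5S,9S,10R)-12,19-dihydroxy-13,14,15,16,17-pentanor-ent-labdan-8-one | OC[C@]1(C)CCC[C@@]2(C)[C@H](CCO)C(=O)CC[C@H]12 | intermediate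
20 | (4R,5S,9R,10S)-13,14,15,16-tetranor-ent-labd-8(17)-ene-12,19-diol | OC[C@]1(C)CCC[C@@]2(C)[C@H](CCO)C(=C)CC[C@H]12 | intermediate
21 | (4R,5S,9R,10S)-12-iodo-13,14,15,16-tetranor-ent-labd-8(17)-en-19-ol | OC[C@]1(C)CCC[C@@]2(C)[C@H](CC[I])C(=C)CC[C@H]12 | intermediate
22 | (4R,5S,9R,10S)-12-iodo-13,14,15,16-tetranor-ent-labd-8(17)-en-19-yl acetate | CC(=O)OC[C@]1(C)CCC[C@@]2(C)[C@H](CC[I])C(=C)CC[C@H]12 | intermediate
23 | 3-bromofuran-2(5H)-one | O=C1OCC=C1Br | starting material
24 | [(4R,5S,9R,10S)-19-acetoxy-13,14,15,16-tetranor-ent-labd-8(17)-en-12-yl]zinc iodide | CC(=O)OC[C@]1(C)CCC[C@@]2(C)[C@H](CC[Zn][I])C(=C)CC[C@H]12 | intermediate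
25 | (4R,5S,9R,10S)-19-acetoxy-ent-labda-8(17),13-dien-16,15-olide (CNP0350004.2) | CC(=O)OC[C@]1(C)CCC[C@@]2(C)[C@H](CCC3=CCOC3=O)C(=C)CC[C@H]12 | target

**Step count and risks**
Total steps: 17. Longest linear sequence: 17 steps (from 1; 8 and 23 are commercial).

The three steps most likely to fail:

Step 3 (conjugate vinylation with formaldehyde trapping). What may go wrong: poor enantiofacial control or competing 1,2-addition at the hindered α-methyl enone next to the ketal, and loss of formaldehyde by retro-aldol cleavage on work-up. Fallback, from 3 back to 7: the conjugate addition is run without chiral ligand with (CH2=CH)2CuLi and Me3SiCl, the silyl enol ether is converted with MeLi into the lithium enolate and trapped with CH2O. This should give racemic material, that is 5 together with its enantiomer (6R,7S)-7-(hydroxymethyl)-7-methyl-6-vinyl-1,4-dioxaspiro[4.5]decan-8-one F1. Oxidation as in step 4 then gives 6 and its enantiomer (6R,7S)-7-methyl-8-oxo-6-vinyl-1,4-dioxaspiro[4.5]decane-7-carbaldehyde F2. The ligand-controlled vinylation of step 5 turns the two enantiomers into diastereomers, 7 and (6R,7S)-7-[(1S)-1-hydroxyprop-2-en-1-yl]-7-methyl-6-vinyl-1,4-dioxaspiro[4.5]decan-8-one F3, which are separated by chromatography; the route continues from 7.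

Step 8 (ring-contracting Ireland–Claisen shift). What may go wrong: incomplete γ-deprotonation or O-silylation, fragmentation of the lactone dienolate (loss of the C1 alkoxide with ketene formation) before the shift, or a slow shift that lets the ketene acetal hydrolyse. Fallback, from 10 back to 14: the same C3–C4 closure is run one oxidation level lower and without an enolate. (iBu)2AlH at −78 °C reduces 10 to the (1S,9S,10S)-lactol (C19 hemiacetal) F4. MsCl/Et3N dehydrates it to the (1S,9S,10S)-cyclic dienol ether O–C19H=C4(CH3)–C5=C6 F5. Heating in xylene at 150 °C should effect the thermal aliphatic Claisen ring contraction of this 2-vinyl-dihydropyran, with the same C1-to-C4 chirality transfer, to (4R,9S,10S)-8,8-ethylenedioxy-13,14,15,16,17-pentanor-ent-labda-1,5,11-trien-19-al F6. NaBH4 then gives 14.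

Step 5 (ligand-controlled vinylation). What may go wrong: a ligand-free, chelate-controlled background addition to the β-keto aldehyde erodes control at C1 (the C1 epimer would end as the C4 epimer after step 8), and deformylation of the β-keto aldehyde. Fallback, from 6 back to 7: ethynylmagnesium bromide adds to the aldehyde to give (6S,7R)-7-(1-hydroxyprop-2-yn-1-yl)-7-methyl-6-vinyl-1,4-dioxaspiro[4.5]decan-8-one F7 as both C1 epimers. Dess–Martin oxidation gives the ynone (6S,7S)-7-methyl-7-propioloyl-6-vinyl-1,4-dioxaspiro[4.5]decan-8-one F8. Noyori asymmetric transfer hydrogenation (RuCl(TsDPEN)(p-cymene), whichever enantiomer gives 1S, in iPrOH) should reduce only the alkynyl ketone to (6S,7R)-7-[(1S)-1-hydroxyprop-2-yn-1-yl]-7-methyl-6-vinyl-1,4-dioxaspiro[4.5]decan-8-one F9. Semi-hydrogenation (H2, Pd/CaCO3–Pb(OAc)2, quinoline) gives 7.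

**Further compounds**
F1 | step 3 | (6R,7S)-7-(hydroxymethyl)-7-methyl-6-vinyl-1,4-dioxaspiro[4.5]decan-8-one | OC[C@]1(C)[C@@H](C=C)C2(OCCO2)CCC1=O
F2 | step 3 | (6R,7S)-7-methyl-8-oxo-6-vinyl-1,4-dioxaspiro[4.5]decane-7-carbaldehyde | O=C[C@]1(C)[C@@H](C=C)C2(OCCO2)CCC1=O
F3 | step 3 | (6R,7S)-7-[(1S)-1-hydroxyprop-2-en-1-yl]-7-methyl-6-vinyl-1,4-dioxaspiro[4.5]decan-8-one | C=C[C@H](O)[C@]1(C)[C@@H](C=C)C2(OCCO2)CCC1=O
F4 | step 8 | (1S,9S,10S)-lactol of 10 (C19 hemiacetal, both anomers) | C=C[C@@H]1OC(O)C(C)=C2CCC3(OCCO3)[C@@H](C=C)[C@]12C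
F5 | step 8 | (1S,9S,10S)-cyclic dienol ether O–C19H=C4(CH3)–C5=C6 | C=C[C@@H]1OC=C(C)C2=CCC3(OCCO3)[C@@H](C=C)[C@]12C
F6 | step 8 | (4R,9S,10S)-8,8-ethylenedioxy-13,14,15,16,17-pentanor-ent-labda-1,5,11-trien-19-al | O=C[C@]1(C)CC=C[C@@]2(C)[C@H](C=C)C3(OCCO3)CC=C12
F7 | step 5 | (6S,7R)-7-(1-hydroxyprop-2-yn-1-yl)-7-methyl-6-vinyl-1,4-dioxaspiro[4.5]decan-8-one (both C1 epimers) | C#CC(O)[C@@]1(C)[C@H](C=C)C2(OCCO2)CCC1=O
F8 | step 5 | (6S,7S)-7-methyl-7-propioloyl-6-vinyl-1,4-dioxaspiro[4.5]decan-8-one | C#CC(=O)[C@@]1(C)[C@H](C=C)C2(OCCO2)CCC1=O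
F9 | step 5 | (6S,7R)-7-[(1S)-1-hydroxyprop-2-yn-1-yl]-7-methyl-6-vinyl-1,4-dioxaspiro[4.5]decan-8-one | C#C[C@H](O)[C@@]1(C)[C@H](C=C)C2(OCCO2)CCC1=O
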